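**Retrosynthetic overview**

1. Endgame on ring B and the side chain: the butenolide comes from C12–C13 alkylation of 3-(phenylsulfanyl)oxolan-2-one and sulfoxide elimination; C8=C17 from methylenation of an 8-ketone; C9–C11 from a B-alkyl Suzuki coupling at the C9 enol triflate, with H-9α set by hydroboration from the α face.
2. The C19 methyl ester and the C20 acetoxymethyl group arise together by α-ketol cleavage of a cyclopentanone (C19–C20) that bridges C4 and C10; that ketone comes from reductive opening of the C1–C20 bond of a cyclopropyl ketone.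
3. Key disconnection C10–C20: the diazomethyl ketone on C4 (C19 carbonyl, diazo carbon = C20) adds as a rhodium carbenoid across C1=C10. The strategy rests on C19 (axial on C4) and C20 (axial on C10) being 1,3-diaxial on the β face of ring A, so a carbon grown from the C19 carbonyl can reach C10 only on the face where C20 must stand.
4. The Δ1(10)-octalin acid comes from a catalytic enantioselective Diels–Alder reaction of 6-ethenyl-1,4-dioxaspiro[4.5]dec-6-ene with methacrolein, which sets C4 and C5.
5. Ring order: ring B (cyclohexenone, bought) → ring A (Diels–Alder) → temporary cyclopropane and cyclopentanone (key step; both opened again) → butenolide ring (last).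

Key step: step 7

Remark 1: all decalin intermediates carry the labdane numbers of the target (C1–C20); β is the face of C20, α the face of H-5 and H-9.
Remark 2: the oxazaborolidinium from (S)-α,α-diphenylprolinol is taken to deliver the diene to the Re face at C-α of methacrolein, as it does with 2-substituted acroleins; if the sense were opposite, the catalyst from (R)-α,α-diphenylprolinol would be used and nothing else changes.
Remark 3: 3-(phenylsulfanyl)oxolan-2-one is made (step 20), not bought.

**Route**

Step 1
Reactants: 1 cyclohex-2-en-1-one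
Product: 2 2-iodocyclohex-2-en-1-one
Conditions: I2, pyridine/CH2Cl2 (1:1), 0 °C → rt
Reagents that add atoms: iodine, II
Why: Pyridine-mediated α-iodination of the enone (conjugate addition of pyridine, iodination of the enolate, elimination) should give the 2-iodoenone regiospecifically; no stereocentre is formed.

Step 2
Reactants: 2 2-iodocyclohex-2-en-1-one
Product: 3 6-iodo-1,4-dioxaspiro[4.5]dec-6-ene
Conditions: HOCH2CH2OH, p-TsOH·H2O (cat.), benzene, reflux, Dean–Stark
Reagents that add atoms: ethane-1,2-diol, OCCO
Why: Acid-catalysed ketalisation with azeotropic removal of water masks the ketone while the vinylic iodine keeps the double bond in place; ketalising before the coupling avoids free 2-vinylcyclohex-2-enone, which dimerises readily.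

Step 3
Reactants: 3 6-iodo-1,4-dioxaspiro[4.5]dec-6-ene; 4 tributyl(vinyl)stannane
Product: 5 6-ethenyl-1,4-dioxaspiro[4.5]dec-6-ene
Conditions: Pd(PPh3)4 (5 mol %), CuI (10 mol %), CsF, DMF, 45 °C
Reagents that add atoms: none
Why: Stille coupling of the alkenyl iodide with the vinylstannane (oxidative addition, fluoride- and copper-assisted transmetalation, reductive elimination) runs under neutral conditions, so the ketal should survive and the 1,3-diene results.

Step 4
Reactants: 5 6-ethenyl-1,4-dioxaspiro[4.5]dec-6-ene; 6 methacrolein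
Product: 7 9,9-ethylenedioxy-4α-methyl-5α-H-octal-1(10)-ene-4β-carbaldehyde
Conditions: (S)-3,3-diphenyl-1-(o-tolyl)pyrrolo[1,2-c][1,3,2]oxazaborolidine protonated with HN(SO2CF3)2 (15 mol %), CH2Cl2, −78 → −40 °C
Reagents that add atoms: none
Why: Lewis-acid-catalysed Diels–Alder reaction in which the alkyl-substituted ring terminus of the diene and the inductively withdrawing ketal on its inner carbon send the CH2 of methacrolein to the unsubstituted vinyl terminus so that the quaternary carbon (C4) bonds to C5, the formyl-endo transition state places CHO cis to C6 (4β-CHO, 5α-H), and the chiral oxazaborolidinium shields one face of the coordinated s-trans aldehyde so that the diene adds to the Re face at C-α, which fixes the absolute configuration of C4 and C5.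

Step 5
Reactants: 7 9,9-ethylenedioxy-4α-methyl-5α-H-octal-1(10)-ene-4β-carbaldehyde
Product: 8 9,9-ethylenedioxy-4α-methyl-5α-H-octal-1(10)-ene-4β-carboxylic acid
Conditions: NaClO2, NaH2PO4, 2-methylbut-2-ene, t-BuOH/H2O, 0 °C → rt
Reagents that add atoms: sodium chlorite, [Na+].[O-]Cl=O
Why: Pinnick oxidation converts the hindered, non-enolisable aldehyde into the acid at a buffered pH the dioxolane tolerates, and 2-methylbut-2-ene scavenges HOCl so that the C1=C10 olefin is left alone; no stereocentre changes.

Step 6
Reactants: 8 9,9-ethylenedioxy-4α-methyl-5α-H-octal-1(10)-ene-4β-carboxylic acid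
Product: 10 4β-diazoacetyl-9,9-ethylenedioxy-4α-methyl-5α-H-octal-1(10)-ene, via acid chloride 9 (not isolated)
Conditions: Me2C=C(Cl)NMe2, CH2Cl2, 0 °C → rt; then CH2N2 (excess), Et2O, 0 °C → rt
Reagents that add atoms: diazomethane, C=[N+]=[N-]
Why: The α-chloroenamine makes the acid chloride without releasing HCl (the ketal survives), and acylation of excess diazomethane (first stage of the Arndt–Eistert sequence) gives the diazomethyl ketone while the second equivalent consumes the HCl; C4 is quaternary, so nothing can epimerise.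

Step 7
Reactants: 10 4β-diazoacetyl-9,9-ethylenedioxy-4α-methyl-5α-H-octal-1(10)-ene
Product: 11 cyclopropyl ketone in which C20 is bonded to C19 (C=O), C1β and C10β (9,9-ethylenedioxy, 4α-methyl, 5α-H)
Conditions: Rh2(OAc)4 (1 mol %), CH2Cl2, 40 °C, slow addition of 10 at high dilution
Reagents that add atoms: none
Why: Rh2(OAc)4 takes N2 from the diazo carbon to give an electrophilic rhodium carbenoid at C20, which adds in one concerted, asynchronous [2+1] step across the nucleophilic trisubstituted C1=C10 olefin and forms C20–C10 and C20–C1. The closest known reaction is the rhodium- or copper-catalysed intramolecular cyclopropanation of cyclohex-3-enyl diazomethyl ketones, to which 10 corresponds atom for atom. The cyclopentanone ring C4–C19–C20–C10–C5 closes in the bicyclo[3.1.0]hexan-2-one mode (the carbenoid carbon bonds to the nearer olefin carbon through a five-membered ring), and the cyclopropane C1–C10–C20 closes by the [2+1] addition itself. The new centres C10, C1 and C20 are all set by the tether: the acyl group is axial (β) on C4 and trans to H-5, so the carbenoid reaches only the β face of the olefin, C20 ends cis to C19 and trans to H-5, and the cis fusion of the three-membered ring fixes C1 and C20. The step needs chemoselectivity for C=C addition over 1,5 C–H insertion at C2 or C6 and over attack on a dioxolane oxygen; this is secured by the 1,3-diaxial proximity of the carbenoid to the electron-rich olefin and by slow addition at high dilution, which also suppresses carbene dimerisation.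

Step 8
Reactants: 11 cyclopropyl ketone
Product: 13 bridged cyclopentanone (19-oxo; C20 methylene joins C19 to C10β; C1 is CH2), via lithium enolate 12 (not isolated)
Conditions: Li (2.5 equiv), t-BuOH (1 equiv), NH3(l)/THF, −78 °C; then NH4Cl
Reagents that add atoms: none
Why: Dissolving-metal reduction of the conjugated cyclopropyl ketone should open the C1–C20 bond, which lies outside the cyclopentanone ring, is the better aligned of the two with the carbonyl π system and leaves a secondary instead of a tertiary carbanion, so that C20 stays on C10 as a methylene and the C19–C20 lithium enolate is protonated on quench; C4, C5 and C10 are untouched.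

Step 9
Reactants: 13 bridged cyclopentanone
Product: 15 20-hydroxy ketone (C20 epimers both usable), via potassium enolate 14 (not isolated)
Conditions: KN(SiMe3)2, THF, −78 °C; then 3-phenyl-2-(phenylsulfonyl)oxaziridine, −78 °C; aq. NH4Cl
Reagents that add atoms: 3-phenyl-2-(phenylsulfonyl)oxaziridine, O=S(=O)(c1ccccc1)N1OC1c1ccccc1
Why: Enolate oxidation with the Davis oxaziridine: C4 is quaternary, so the ketone can enolise only toward C20, and the configuration of the new carbinol carbon is irrelevant because step 10 destroys it.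

Step 10
Reactants: 15 20-hydroxy ketone
Product: 16 methyl 9,9-ethylenedioxy-20-oxo-11,12,13,14,15,16,17-heptanorlabdan-19-oate
Conditions: Pb(OAc)4, MeOH/toluene (1:1), 0 °C
Reagents that add atoms: methanol, CO
Why: Lead tetraacetate cleavage of the α-ketol through its methanol hemiketal (Criegee-type glycol cleavage) breaks C19–C20 and should deliver directly the C19 methyl ester on C4 and the C20 aldehyde on C10 without touching a stereocentre.

Step 11
Reactants: 16 methyl 9,9-ethylenedioxy-20-oxo-11,12,13,14,15,16,17-heptanorlabdan-19-oate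
Product: 18 methyl 20-acetoxy-9,9-ethylenedioxy-11,12,13,14,15,16,17-heptanorlabdan-19-oate, via aluminium alkoxide 17 (not isolated)
Conditions: i-Bu2AlH (1.1 equiv), CH2Cl2, −78 °C; then pyridine, DMAP, Ac2O, −78 → 0 °C
Reagents that add atoms: acetic anhydride, CC(=O)OC(C)=O
Why: i-Bu2AlH at −78 °C reduces only the aldehyde (the axial neopentyl C19 ester and the ketal are inert) and the aluminium alkoxide is acetylated in the same flask, as in the reductive acetylation of esters, so that a free C20 alkoxide, which would lactonise onto the 1,3-diaxial C19 ester, is never released.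

Step 12
Reactants: 18 methyl 20-acetoxy-9,9-ethylenedioxy-11,12,13,14,15,16,17-heptanorlabdan-19-oate
Product: 19 methyl 20-acetoxy-9-oxo-11,12,13,14,15,16,17-heptanorlabdan-19-oate
Conditions: p-TsOH·H2O (cat.), acetone/H2O (10:1), 40 °C
Reagents that add atoms: water, O
Why: Acid-catalysed hydrolysis of the dioxolane frees the C9 ketone under conditions mild enough for the acetate and the hindered methyl ester; C10 is quaternary, so the β-acetoxy ketone cannot eliminate.

Step 13
Reactants: 19 methyl 20-acetoxy-9-oxo-11,12,13,14,15,16,17-heptanorlabdan-19-oate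
Product: 20 methyl 20-acetoxy-9-(trifluoromethylsulfonyloxy)-11,12,13,14,15,16,17-heptanorlabd-8-en-19-oate
Conditions: Tf2O, 2,6-di-tert-butyl-4-methylpyridine, CH2Cl2, 0 °C → rt
Reagents that add atoms: trifluoromethanesulfonic anhydride, O=S(=O)(OS(=O)(=O)C(F)(F)F)C(F)(F)F
Why: Triflation of the ketone with Tf2O and a hindered, non-nucleophilic pyridine gives the enol triflate, which can form only toward C8 because C10 is quaternary, and no metal enolate is made that could attack the neighbouring C20 acetate.

Step 14
Reactants: 20 methyl 20-acetoxy-9-(trifluoromethylsulfonyloxy)-11,12,13,14,15,16,17-heptanorlabd-8-en-19-oate; 21 tert-butyldimethyl(vinyloxy)silane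
Product: 23 methyl 20-acetoxy-12-(tert-butyldimethylsilyloxy)-13,14,15,16,17-pentanorlabd-8-en-19-oate, via alkyl-9-BBN 22 (not isolated)
Conditions: 21, 9-BBN-H, THF, 0 °C → rt; then 20, PdCl2(dppf) (5 mol %), AsPh3, aq. K3PO4, DMF, rt → 45 °C
Reagents that add atoms: none
Why: 9-BBN-H adds to the silyl enol ether with boron on the terminal carbon, and B-alkyl Suzuki–Miyaura coupling of this borane with the alkenyl triflate (oxidative addition, base-assisted transmetalation, reductive elimination) forms C9–C11 with C12 already protected as its silyl ether.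

Step 15
Reactants: 23 methyl 20-acetoxy-12-(tert-butyldimethylsilyloxy)-13,14,15,16,17-pentanorlabd-8-en-19-oate
Product: 25 methyl 20-acetoxy-8α-hydroxy-12-(tert-butyldimethylsilyloxy)-13,14,15,16,17-pentanorlabdan-19-oate (9α-H), via alkylborane 24 (not isolated)
Conditions: BH3·SMe2, THF, 0 °C → rt; then NaBO3·4H2O, THF/H2O, rt
Reagents that add atoms: sodium perborate, [Na+].[O-]OB=O
Why: Brown hydroboration–oxidation: boron goes to the less substituted C8 and hydrogen to C9 in a syn addition from the α face, opposite the axial C20 substituent on C10, which sets 9α-H (side chain β, equatorial) and 8α-B, and perborate oxidises the C–B bond with retention at a pH that spares the acetate.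

Step 16
Reactants: 25 methyl 20-acetoxy-8α-hydroxy-12-(tert-butyldimethylsilyloxy)-13,14,15,16,17-pentanorlabdan-19-oate
Product: 26 methyl 20-acetoxy-8-oxo-12-(tert-butyldimethylsilyloxy)-13,14,15,16,17-pentanorlabdan-19-oate
Conditions: Dess–Martin periodinane, NaHCO3, CH2Cl2, rt
Reagents that add atoms: none
Why: Dess–Martin oxidation of the secondary alcohol under buffered, non-epimerising conditions gives the 8-ketone; C9 already carries the more stable equatorial side chain.

Step 17
Reactants: 26 methyl 20-acetoxy-8-oxo-12-(tert-butyldimethylsilyloxy)-13,14,15,16,17-pentanorlabdan-19-oate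
Product: 27 methyl 20-acetoxy-12-(tert-butyldimethylsilyloxy)-13,14,15,16-tetranorlabd-8(17)-en-19-oate
Conditions: Zn, CH2Br2, TiCl4, THF (reagent preformed at 0–5 °C); then 26, CH2Cl2, rt
Reagents that add atoms: dibromomethane, BrCBr
Why: Takai–Lombardo methylenation: the zinc–titanium methylene reagent is non-basic and selective for ketones over esters, so the exocyclic C8=C17 olefin should form without epimerising C9 or touching the acetate and the methyl ester.

Step 18
Reactants: 27 methyl 20-acetoxy-12-(tert-butyldimethylsilyloxy)-13,14,15,16-tetranorlabd-8(17)-en-19-oate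
Product: 28 methyl 20-acetoxy-12-hydroxy-13,14,15,16-tetranorlabd-8(17)-en-19-oate
Conditions: HF·pyridine, pyridine, THF, 0 °C → rt
Reagents that add atoms: none
Why: Fluoride-mediated cleavage of the primary silyl ether with buffered HF·pyridine leaves the acetate, the ester and the exocyclic olefin alone.

Step 19
Reactants: 28 methyl 20-acetoxy-12-hydroxy-13,14,15,16-tetranorlabd-8(17)-en-19-oate
Product: 29 methyl 20-acetoxy-12-iodo-13,14,15,16-tetranorlabd-8(17)-en-19-oate
Conditions: I2, PPh3, imidazole, CH2Cl2, 0 °C → rt
Reagents that add atoms: iodine, II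
Why: Appel-type iodination converts the primary alcohol into the iodide by iodide displacement of the alkoxyphosphonium at the unhindered C12.

Step 20
Reactants: 30 3-bromooxolan-2-one; 31 benzenethiol
Product: 32 3-(phenylsulfanyl)oxolan-2-one
Conditions: Et3N, CH2Cl2, 0 °C → rt
Reagents that add atoms: none
Why: Thiolate displacement of the activated α-bromide of the lactone in an SN2 reaction gives the α-phenylsulfanyl lactone (racemic; its stereocentre is lost in step 22).

Step 21
Reactants: 29 methyl 20-acetoxy-12-iodo-13,14,15,16-tetranorlabd-8(17)-en-19-oate; 32 3-(phenylsulfanyl)oxolan-2-one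
Product: 34 methyl 20-acetoxy-13-(phenylsulfanyl)labd-8(17)-en-16,15-olid-19-oate (C13 epimers), via sodium enolate 33 (not isolated)
Conditions: 32 (1.5 equiv), NaN(SiMe3)2 (1.4 equiv), THF, −78 → 0 °C; then 29, DMPU, 0 °C → rt
Reagents that add atoms: none
Why: Alkylation of the sulfur-stabilised lactone enolate, preformed with less than one equivalent of base so that no free amide remains to attack the acetate, with the primary iodide forms C12–C13; the mixture at C13 is of no consequence.

Step 22
Reactants: 34 methyl 20-acetoxy-13-(phenylsulfanyl)labd-8(17)-en-16,15-olid-19-oate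
Product: 36 methyl (4S,5R,9S,10S)-20-acetoxylabda-8(17),13-dien-16,15-olid-19-oate (target), via sulfoxide 35 (not isolated)
Conditions: mCPBA (1.0 equiv), CH2Cl2, −78 °C; then CaCO3, toluene, 110 °C
Reagents that add atoms: none
Why: Oxidation of the sulfide to the sulfoxide at −78 °C (faster than epoxidation of the 1,1-disubstituted olefin) and thermal syn-elimination of benzenesulfenic acid toward the ring hydrogen at C14 should give the endocyclic α-substituted butenolide and complete the target.

**Compound list**

1 | cyclohex-2-en-1-one | O=C1C=CCCC1 | starting material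
2 | 2-iodocyclohex-2-en-1-one | O=C1C(I)=CCCC1 | intermediate
3 | 6-iodo-1,4-dioxaspiro[4.5]dec-6-ene | IC1=CCCCC12OCCO2 | intermediate
4 | tributyl(vinyl)stannane | C=C[Sn](CCCC)(CCCC)CCCC | starting material
5 | 6-ethenyl-1,4-dioxaspiro[4.5]dec-6-ene | C=CC1=CCCCC12OCCO2 | intermediate
6 | methacrolein | CC(=C)C=O | starting material
7 | 9,9-ethylenedioxy-4α-methyl-5α-H-octal-1(10)-ene-4β-carbaldehyde | C1CC[C@@H]2C(=CCC[C@]2(C)C=O)C13OCCO3 | intermediate
8 | 9,9-ethylenedioxy-4α-methyl-5α-H-octal-1(10)-ene-4β-carboxylic acid | C1CC[C@@H]2C(=CCC[C@]2(C)C(=O)O)C13OCCO3 | intermediate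
9 | acid chloride of 8 | C1CC[C@@H]2C(=CCC[C@]2(C)C(=O)Cl)C13OCCO3 | intermediate
10 | 4β-diazoacetyl-9,9-ethylenedioxy-4α-methyl-5α-H-octal-1(10)-ene (diazo carbon = C20) | [N-]=[N+]=CC(=O)[C@@]1(C)CCC=C2C3(OCCO3)CCC[C@@H]12 | intermediate
11 | cyclopropyl ketone (C20 bonded to C19, C1β and C10β; 9,9-ethylenedioxy) | O=C1[C@@H]2[C@@H]3CC[C@@]1(C)[C@@H]1CCCC4(OCCO4)[C@@]231 | intermediate
12 | lithium enolate (C19–OLi, C19=C20) | C1CC[C@@H]2[C@@]3(C=C(O[Li])[C@@]2(C)CCC3)C14OCCO4 | intermediate
13 | bridged cyclopentanone (19-oxo; C20 methylene on C10β; 9,9-ethylenedioxy) | C1CC[C@@H]2[C@@]3(CC(=O)[C@@]2(C)CCC3)C14OCCO4 | intermediate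
14 | potassium enolate of 13 | C1CC[C@@H]2[C@@]3(C=C(O[K])[C@@]2(C)CCC3)C14OCCO4 | intermediate
15 | 20-hydroxy derivative of 13 (C20 epimers) | C1CC[C@@H]2[C@@]3(C(O)C(=O)[C@@]2(C)CCC3)C14OCCO4 | intermediate
16 | methyl 9,9-ethylenedioxy-20-oxo-11,12,13,14,15,16,17-heptanorlabdan-19-oate | C1CC[C@@H]2[C@](C=O)(CCC[C@]2(C)C(=O)OC)C13OCCO3 | intermediate
17 | diisobutylaluminium C20-alkoxide | C1CC[C@@H]2[C@](CO[Al](CC(C)C)CC(C)C)(CCC[C@]2(C)C(=O)OC)C13OCCO3 | intermediate
18 | methyl 20-acetoxy-9,9-ethylenedioxy-11,12,13,14,15,16,17-heptanorlabdan-19-oate | C1CC[C@@H]2[C@](COC(C)=O)(CCC[C@]2(C)C(=O)OC)C13OCCO3 | intermediate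
19 | methyl 20-acetoxy-9-oxo-11,12,13,14,15,16,17-heptanorlabdan-19-oate | C1CC[C@@H]2[C@](COC(C)=O)(CCC[C@]2(C)C(=O)OC)C1=O | intermediate
20 | methyl 20-acetoxy-9-(trifluoromethylsulfonyloxy)-11,12,13,14,15,16,17-heptanorlabd-8-en-19-oate | C1C[C@@H]2[C@](COC(C)=O)(CCC[C@]2(C)C(=O)OC)C(OS(=O)(=O)C(F)(F)F)=C1 | intermediate
21 | tert-butyldimethyl(vinyloxy)silane | C=CO[Si](C)(C)C(C)(C)C | starting material
22 | 9-[2-(tert-butyldimethylsilyloxy)ethyl]-9-borabicyclo[3.3.1]nonane | CC(C)(C)[Si](C)(C)OCCB1C2CCCC1CCC2 | intermediate
23 | methyl 20-acetoxy-12-(tert-butyldimethylsilyloxy)-13,14,15,16,17-pentanorlabd-8-en-19-oate | C1C[C@@H]2[C@](COC(C)=O)(CCC[C@]2(C)C(=O)OC)C(CCO[Si](C)(C)C(C)(C)C)=C1 | intermediate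
24 | 8α-boryl compound (shown as the monoalkylborane), 9α-H | B[C@@H]1CC[C@@H]2[C@](COC(C)=O)(CCC[C@]2(C)C(=O)OC)[C@H]1CCO[Si](C)(C)C(C)(C)C | intermediate
25 | methyl 20-acetoxy-8α-hydroxy-12-(tert-butyldimethylsilyloxy)-13,14,15,16,17-pentanorlabdan-19-oate | O[C@@H]1CC[C@@H]2[C@](COC(C)=O)(CCC[C@]2(C)C(=O)OC)[C@H]1CCO[Si](C)(C)C(C)(C)C | intermediate
26 | methyl 20-acetoxy-8-oxo-12-(tert-butyldimethylsilyloxy)-13,14,15,16,17-pentanorlabdan-19-oate | O=C1CC[C@@H]2[C@](COC(C)=O)(CCC[C@]2(C)C(=O)OC)[C@H]1CCO[Si](C)(C)C(C)(C)C | intermediate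
27 | methyl 20-acetoxy-12-(tert-butyldimethylsilyloxy)-13,14,15,16-tetranorlabd-8(17)-en-19-oate | C=C1CC[C@@H]2[C@](COC(C)=O)(CCC[C@]2(C)C(=O)OC)[C@H]1CCO[Si](C)(C)C(C)(C)C | intermediate
28 | methyl 20-acetoxy-12-hydroxy-13,14,15,16-tetranorlabd-8(17)-en-19-oate | C=C1CC[C@@H]2[C@](COC(C)=O)(CCC[C@]2(C)C(=O)OC)[C@H]1CCO | intermediate
29 | methyl 20-acetoxy-12-iodo-13,14,15,16-tetranorlabd-8(17)-en-19-oate | C=C1CC[C@@H]2[C@](COC(C)=O)(CCC[C@]2(C)C(=O)OC)[C@H]1CCI | intermediate
30 | 3-bromooxolan-2-one | O=C1OCCC1Br | starting material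
31 | benzenethiol | Sc1ccccc1 | starting material
32 | 3-(phenylsulfanyl)oxolan-2-one | O=C1OCCC1Sc1ccccc1 | intermediate
33 | sodium enolate of 32 | [Na]OC1=C(Sc2ccccc2)CCO1 | intermediate
34 | methyl 20-acetoxy-13-(phenylsulfanyl)labd-8(17)-en-16,15-olid-19-oate (C13 epimers) | C=C1CC[C@@H]2[C@](COC(C)=O)(CCC[C@]2(C)C(=O)OC)[C@H]1CCC1(Sc3ccccc3)CCOC1=O | intermediate
35 | sulfoxide of 34 | C=C1CC[C@@H]2[C@](COC(C)=O)(CCC[C@]2(C)C(=O)OC)[C@H]1CCC1(S(=O)c3ccccc3)CCOC1=O | intermediate
36 | methyl (4S,5R,9S,10S)-20-acetoxylabda-8(17),13-dien-16,15-olid-19-oate | C=C1CC[C@@H]2[C@](COC(C)=O)(CCC[C@]2(C)C(=O)OC)[C@H]1CCC1=CCOC1=O | target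

**Step count**

Total: 22 steps. Longest linear sequence: 21 steps (steps 1–19, 21 and 22, from cyclohex-2-en-1-one); step 20 is a one-step side branch.

**Steps most likely to fail, with fallbacks**

Step 4. The strongly acidic catalyst may ionise the allylic dioxolane of the diene, and facial or endo control may erode at the hindered ring terminus of the diene. Fallback (sets out from 5 and 6, comes back at 8): the cycloaddition is run without a chiral catalyst (toluene, 100 °C, BHT) to give, after chromatographic removal of the exo isomer, the racemic endo aldehyde F1; Pinnick oxidation as in step 5 gives the racemic acid F2. Crystallisation with 1-phenylethylamine (one antipode, whichever gives the less soluble salt of the wanted acid) gives the 1-phenylethylammonium salt F3 of the 4β-carboxylic acid, and cold aqueous citric acid liberates 8.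

Step 7. The carbenoid may be diverted into 1,5 C–H insertion at C2 or C6, into dimerisation, or into ylide formation with a dioxolane oxygen. Fallback (sets out from 9, comes back at 13): acylation of LiCH2CO2Me (from methyl acetate and LiN(i-Pr)2, THF, −78 °C) with 9 gives the β-keto ester F4; diazo transfer (4-acetamidobenzenesulfonyl azide, Et3N, MeCN) gives the α-diazo-β-keto ester F5. The stabilised copper carbenoid (Cu(acac)2, toluene, reflux), which is more selective for C=C addition, gives the cyclopropane keto ester F6. Li/NH3 opens C1–C20 to the β-keto ester F7, and Krapcho dealkoxycarbonylation (LiCl, wet DMSO, 140 °C) gives 13.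

Step 8. Ring opening may break C10–C20 instead of C1–C20, since the two bonds lie almost symmetrically about the carbonyl plane, or the ketone may be over-reduced. Fallback (sets out from 11, comes back at 13): nucleophilic homoconjugate opening with PhSeNa (from PhSeSePh and NaBH4; DMF, 18-crown-6, 100 °C) can only attack the secondary C1 in an SN2 sense, because C10 is quaternary. It gives the 1α-phenylselanyl ketone F8 with C20 left on C10, and Bu3SnH/AIBN (toluene, 90 °C) removes the selenium to give 13.

**Further compounds**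

F1 | step 4 | racemic 9,9-ethylenedioxy-4-methyl-octal-1(10)-ene-4-carbaldehyde (endo adduct, both enantiomers) | C1CC[C@@H]2C(=CCC[C@]2(C)C=O)C13OCCO3.C1CC[C@H]2C(=CCC[C@@]2(C)C=O)C13OCCO3
F2 | step 4 | racemic 9,9-ethylenedioxy-4-methyl-octal-1(10)-ene-4-carboxylic acid (both enantiomers) | C1CC[C@@H]2C(=CCC[C@]2(C)C(=O)O)C13OCCO3.C1CC[C@H]2C(=CCC[C@@]2(C)C(=O)O)C13OCCO3
F3 | step 4 | 1-phenylethylammonium salt of acid 8 (amine stereocentre left unspecified in the SMILES) | C1CC[C@@H]2C(=CCC[C@]2(C)C(=O)[O-])C13OCCO3.CC([NH3+])c1ccccc1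
F4 | step 7 | methyl 3-oxo-3-(9,9-ethylenedioxy-4α-methyl-5α-H-octal-1(10)-en-4β-yl)propanoate | C1CC[C@@H]2C(=CCC[C@]2(C)C(=O)CC(=O)OC)C13OCCO3
F5 | step 7 | methyl 2-diazo-3-oxo-3-(9,9-ethylenedioxy-4α-methyl-5α-H-octal-1(10)-en-4β-yl)propanoate | C1CC[C@@H]2C(=CCC[C@]2(C)C(=O)C(=[N+]=[N-])C(=O)OC)C13OCCO3
F6 | step 7 | cyclopropyl ketone 11 carrying CO2Me on C20 | C1CC[C@@H]2[C@@]3([C@]4(C(=O)OC)C(=O)[C@@]2(C)CC[C@H]34)C15OCCO5
F7 | step 7 | bridged cyclopentanone 13 carrying CO2Me on C20 (C20 epimers) | C1CC[C@@H]2[C@@]3(C(C(=O)OC)C(=O)[C@@]2(C)CCC3)C14OCCO4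
F8 | step 8 | 1α-(phenylselanyl) derivative of bridged cyclopentanone 13 | C1CC[C@@H]2[C@@]3(CC(=O)[C@@]2(C)CC[C@@H]3[Se]c5ccccc5)C14OCCO4
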